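The hexasubstituted quinone ring (C1=O, C2–OH, C3–OMe, C4=O, C5–hexaprenyl, C6–CH3) is built last, by disconnecting the C1–C6 bond between the carbonyl carbon next to C–OH and the methyl-bearing carbon. A Moore-type thermal ring expansion forms this bond: a 4-alkenyl-4-hydroxycyclobutenone opens to a dienylketene whose 6π-electrocyclization closes the ring, and oxidation gives the quinone. The step exploits the four contiguous oxygenated ring carbons C1–C4, which map onto a squaric acid ester (tert-butyl marks the future OH, methyl the OMe), and the adjacent C5/C6 carbon substituents, which map onto one trisubstituted alkenyllithium carrying the complete all-E hexaprenyl chain, assembled from two farnesyl units.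

Key step: step 11

Remark: the target has no stereocentre; its five E trisubstituted olefins are inherited from (2E,6E)-farnesyl building blocks, and the sulfone and carbinol centres formed on the way are racemic and are erased later.
Abbreviations: "hexaprenyl" = (2E,6E,10E,14E,18E)-3,7,11,15,19,23-hexamethyltetracosa-2,6,10,14,18,22-hexaen-1-yl; "C27 alkenyl" = (5E,9E,13E,17E,21E)-6,10,14,18,22,26-hexamethylheptacosa-2,5,9,13,17,21,25-heptaen-3-yl (a but-2-en-2-yl unit carrying hexaprenyl minus its C1 on C4; the substituent on C3 is always cis to the C1 methyl).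

Step 1
Reactants: 1 (2E,6E)-farnesyl acetate
Product: 2 (2E,6E,10E)-12-hydroxy-3,7,11-trimethyldodeca-2,6,10-trien-1-yl acetate
Conditions: SeO2 (10 mol %), t-BuOOH, salicylic acid (10 mol %), CH2Cl2, 25 °C
Reagents that add atoms: tert-butyl hydroperoxide CC(C)(C)OO; selenium dioxide O=[Se]=O (catalytic oxygen carrier)
Why: Sharpless allylic oxidation (ene reaction, then 2,3-sigmatropic shift) attacks the electron-richest terminal olefin at its E methyl group, so the allylic alcohol should form with E geometry while the olefin next to the acetate is spared.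

Step 2
Reactants: 2 (2E,6E,10E)-12-hydroxyfarnesyl acetate
Product: 3 (2E,6E,10E)-12-bromo-3,7,11-trimethyldodeca-2,6,10-trien-1-yl acetate
Conditions: CBr4, PPh3, CH2Cl2, 0 °C
Reagents that add atoms: carbon tetrabromide BrC(Br)(Br)Br
Why: Appel bromination displaces the oxyphosphonium at the primary allylic carbon by SN2, without allylic transposition or loss of E geometry.

Step 3
Reactants: 4 (2E,6E)-farnesyl bromide
Product: 5 (2E,6E)-farnesyl phenyl sulfone
Conditions: PhSO2Na, DMF, 25 °C
Reagents that add atoms: sodium benzenesulfinate [Na+].[O-]S(=O)c1ccccc1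
Why: SN2 S-alkylation of the sulfinate gives the allylic sulfone that serves as the C1 carbanion equivalent of the tail farnesyl unit.

Step 4
Reactants: 5 (2E,6E)-farnesyl phenyl sulfone; 3 (2E,6E,10E)-12-bromofarnesyl acetate
Product: 7 (2E,6E,10E,14E,18E)-3,7,11,15,19,23-hexamethyl-13-(phenylsulfonyl)tetracosa-2,6,10,14,18,22-hexaen-1-yl acetate (racemic at C13), via lithiated sulfone 6 (not isolated)
Conditions: n-BuLi, THF/DMPU, −78 °C; then 3, −78 → −40 °C
Reagents that add atoms: none
Why: Alkylation of the sulfonyl-stabilized carbanion by the allylic bromide (Julia-type head-to-tail prenyl coupling) should outrun attack on the acetate at −78 °C and leaves all olefin geometries untouched; the racemic sulfone centre is removed in step 5.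

Step 5
Reactants: 7 C13-phenylsulfonyl hexaprenyl acetate
Product: 8 (2E,6E,10E,14E,18E)-3,7,11,15,19,23-hexamethyltetracosa-2,6,10,14,18,22-hexaen-1-ol (all-E hexaprenol)
Conditions: PdCl2(dppp) (5 mol %), LiBHEt3, THF, 0 °C
Reagents that add atoms: none
Why: Palladium-catalysed reductive desulfonylation of the allylic sulfone delivers hydride to the less substituted π-allyl terminus, which keeps the position and E geometry of the trisubstituted olefin, and the same hydride cleaves the acetate.

Step 6
Reactants: 8 all-E hexaprenol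
Product: 9 all-E hexaprenyl bromide
Conditions: PBr3, Et2O, 0 °C
Reagents that add atoms: phosphorus tribromide BrP(Br)Br
Why: Bromination of the primary allylic alcohol through its phosphite ester proceeds at low temperature without allylic rearrangement, as in the preparation of farnesyl bromide.

Step 7
Reactants: 10 tributyl(prop-1-yn-1-yl)stannane; 9 all-E hexaprenyl bromide
Product: 12 tributyl[(2Z,5E,9E,13E,17E,21E)-6,10,14,18,22,26-hexamethylheptacosa-2,5,9,13,17,21,25-heptaen-3-yl]stannane, via stannylated alkenylzirconocene chloride 11 (not isolated)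
Conditions: Cp2Zr(H)Cl, THF, 25 °C; then 9, Pd(PPh3)4 (5 mol %), ZnCl2 (20 mol %), THF, 25 °C
Reagents that add atoms: none
Why: syn-Hydrozirconation of the stannylalkyne places zirconium on the tin-bearing carbon, and Negishi-type palladium-catalysed alkenyl–allyl coupling transfers only the C–Zr bond, with retention, to the primary terminus of the allylic bromide, so the skipped diene should form with tin cis to the methyl group (2Z) and the E olefins unchanged.

Step 8
Reactants: 13 dimethyl squarate (3,4-dimethoxycyclobut-3-ene-1,2-dione)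
Product: 14 3-hydroxy-4-methoxycyclobut-3-ene-1,2-dione
Conditions: NaOH (1.0 equiv), THF/H2O, 0 °C; then HCl (1.0 equiv)
Reagents that add atoms: sodium hydroxide [Na+].[OH-]
Why: Addition–elimination of hydroxide at one vinylogous ester carbon stops at the monoester because the vinylogous carboxylate formed is deactivated toward a second attack.

Step 9
Reactants: 14 3-hydroxy-4-methoxycyclobut-3-ene-1,2-dione
Product: 15 3-tert-butoxy-4-methoxycyclobut-3-ene-1,2-dione
Conditions: tert-butyl 2,2,2-trichloroacetimidate, CH2Cl2/cyclohexane, 25 °C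
Reagents that add atoms: tert-butyl 2,2,2-trichloroacetimidate CC(C)(C)OC(=N)C(Cl)(Cl)Cl
Why: The strongly acidic vinylogous acid protonates the imidate and is O-tert-butylated by the ion pair without added acid, and because the two oxygens of its delocalized anion are equivalent only one mixed diester can form.

Step 10
Reactants: 12 (2Z)-C27 alkenyl tributylstannane; 15 3-tert-butoxy-4-methoxycyclobut-3-ene-1,2-dione
Product: 17 2-tert-butoxy-4-hydroxy-3-methoxy-4-[(2Z,5E,9E,13E,17E,21E)-6,10,14,18,22,26-hexamethylheptacosa-2,5,9,13,17,21,25-heptaen-3-yl]cyclobut-2-en-1-one (racemic), via alkenyllithium 16 (not isolated)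
Conditions: n-BuLi, THF, −78 → −40 °C; then added to 15, THF, −78 °C; aq NH4Cl
Reagents that add atoms: none
Why: Tin–lithium exchange proceeds with retention and the alkenyllithium adds 1,2 to the squarate (Moore–Liebeskind protocol) at the carbonyl beside the methoxy-bearing carbon, because the bulky tert-butoxy group shields its own neighbouring carbonyl and lithium can be chelated between the methoxy oxygen and the attacked carbonyl; the racemic carbinol centre is erased in step 11.

Step 11
Reactants: 17 4-(C27 alkenyl)-2-tert-butoxy-4-hydroxy-3-methoxycyclobutenone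
Product: 21 2-tert-butoxy-3-methoxy-6-methyl-5-hexaprenylcyclohexa-2,5-diene-1,4-dione, via dienylketene 18 (not isolated), via cyclohexadienone 19 (not isolated), via hydroquinone 20 (not isolated)
Conditions: PhMe, 110 °C (Ar); then Ag2O, Et2O, 25 °C
Reagents that add atoms: none
Why: Heating should open the cyclobutenone by thermal conrotatory 4π-electrocyclic cleavage of its C(=O)–C(OH) bond, the hydroxyl rotating outward (donor torquoselectivity) so that the alkenyl group lies cis to the new ketene in 18. A 6π-electrocyclization then joins the ketene carbon to the methyl-bearing alkenyl terminus (the C1–C6 bond of the quinone) to give dienone 19, which enolizes to hydroquinone 20, and Ag2O oxidizes 20 to quinone 21. The closest known reaction type is the Moore–Liebeskind ring expansion of 4-alkenyl-4-hydroxycyclobutenones to hydroquinones and quinones. The six-membered carbocycle closes in a pericyclic (disrotatory 6π-electrocyclic) mode; no stereocentre survives, since the only sp3 centre formed (C6 of 19) is lost on enolization, and the cis methyl at the alkenyl terminus only has to turn inward toward the substituent-free sp ketene carbon. The step needs outward rotation of OH (secured by the oxygen lone pairs), ring closure faster than any capture of the ketene (secured by the enforced cis geometry) and inertness of the skipped polyene and the tert-butyl ether at 110 °C; the substitution pattern is fixed by the connectivity of 17 and cannot scramble.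

Step 12
Reactants: 21 2-tert-butoxy-3-methoxy-6-methyl-5-hexaprenyl-1,4-benzoquinone
Product: 23 3-demethylubiquinone-6 (2-hydroxy-3-methoxy-6-methyl-5-hexaprenylcyclohexa-2,5-diene-1,4-dione), via trimethylsilyl ether 22 (not isolated)
Conditions: TMSOTf, 2,6-lutidine, CH2Cl2, 0 °C; then aq citric acid, MeOH
Reagents that add atoms: none
Why: Silyl triflate activates the quinone carbonyl that is vinylogous to the tert-butoxy group, so the tert-butyl cation should leave as isobutene under lutidine buffering (as in silyl-triflate cleavage of tert-butyl esters), sparing the methyl ether and the acid-sensitive polyene; the silyl ether hydrolyses on work-up.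

Compound list
1 | (2E,6E)-3,7,11-trimethyldodeca-2,6,10-trien-1-yl acetate (farnesyl acetate) | CC(C)=CCC/C(C)=C/CC/C(C)=C/COC(C)=O | starting material
2 | (2E,6E,10E)-12-hydroxy-3,7,11-trimethyldodeca-2,6,10-trien-1-yl acetate | OC/C(C)=C/CC/C(C)=C/CC/C(C)=C/COC(C)=O | intermediate
3 | (2E,6E,10E)-12-bromo-3,7,11-trimethyldodeca-2,6,10-trien-1-yl acetate | BrC/C(C)=C/CC/C(C)=C/CC/C(C)=C/COC(C)=O | intermediate
4 | (2E,6E)-1-bromo-3,7,11-trimethyldodeca-2,6,10-triene (farnesyl bromide) | CC(C)=CCC/C(C)=C/CC/C(C)=C/CBr | starting material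
5 | [(2E,6E)-3,7,11-trimethyldodeca-2,6,10-trien-1-yl]sulfonylbenzene (farnesyl phenyl sulfone) | CC(C)=CCC/C(C)=C/CC/C(C)=C/CS(=O)(=O)c1ccccc1 | intermediate
6 | [(2E,6E)-1-lithio-3,7,11-trimethyldodeca-2,6,10-trien-1-yl]sulfonylbenzene | CC(C)=CCC/C(C)=C/CC/C(C)=C/C([Li])S(=O)(=O)c1ccccc1 | intermediate (not isolated)
7 | (2E,6E,10E,14E,18E)-3,7,11,15,19,23-hexamethyl-13-(phenylsulfonyl)tetracosa-2,6,10,14,18,22-hexaen-1-yl acetate, racemic | CC(C)=CCC/C(C)=C/CC/C(C)=C/C(S(=O)(=O)c1ccccc1)C/C(C)=C/CC/C(C)=C/CC/C(C)=C/COC(C)=O | intermediate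
8 | (2E,6E,10E,14E,18E)-3,7,11,15,19,23-hexamethyltetracosa-2,6,10,14,18,22-hexaen-1-ol (hexaprenol) | CC(C)=CCC/C(C)=C/CC/C(C)=C/CC/C(C)=C/CC/C(C)=C/CC/C(C)=C/CO | intermediate
9 | (2E,6E,10E,14E,18E)-1-bromo-3,7,11,15,19,23-hexamethyltetracosa-2,6,10,14,18,22-hexaene (hexaprenyl bromide) | CC(C)=CCC/C(C)=C/CC/C(C)=C/CC/C(C)=C/CC/C(C)=C/CC/C(C)=C/CBr | intermediate
10 | tributyl(prop-1-yn-1-yl)stannane | CC#C[Sn](CCCC)(CCCC)CCCC | starting material
11 | chlorobis(cyclopentadienyl)[1-(tributylstannyl)prop-1-en-1-yl]zirconium, Zr cis to H and Sn cis to CH3 | C/C=C(/[Zr](Cl)(C1C=CC=C1)C1C=CC=C1)[Sn](CCCC)(CCCC)CCCC | intermediate (not isolated)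
12 | tributyl[(2Z,5E,9E,13E,17E,21E)-6,10,14,18,22,26-hexamethylheptacosa-2,5,9,13,17,21,25-heptaen-3-yl]stannane | C/C=C(/C/C=C(\C)CC/C=C(\C)CC/C=C(\C)CC/C=C(\C)CC/C=C(\C)CCC=C(C)C)[Sn](CCCC)(CCCC)CCCC | intermediate
13 | 3,4-dimethoxycyclobut-3-ene-1,2-dione (dimethyl squarate) | COC1=C(OC)C(=O)C1=O | starting material
14 | 3-hydroxy-4-methoxycyclobut-3-ene-1,2-dione | COC1=C(O)C(=O)C1=O | intermediate
15 | 3-tert-butoxy-4-methoxycyclobut-3-ene-1,2-dione | COC1=C(OC(C)(C)C)C(=O)C1=O | intermediate
16 | [(5E,9E,13E,17E,21E)-6,10,14,18,22,26-hexamethylheptacosa-2,5,9,13,17,21,25-heptaen-3-yl]lithium, Li cis to the C1 methyl (2E by the sequence rule) | C/C=C(/C/C=C(\C)CC/C=C(\C)CC/C=C(\C)CC/C=C(\C)CC/C=C(\C)CCC=C(C)C)[Li] | intermediate (not isolated)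
17 | 2-tert-butoxy-4-hydroxy-3-methoxy-4-[(2Z,5E,9E,13E,17E,21E)-6,10,14,18,22,26-hexamethylheptacosa-2,5,9,13,17,21,25-heptaen-3-yl]cyclobut-2-en-1-one, racemic | COC1=C(OC(C)(C)C)C(=O)C1(O)/C(=C\C)C/C=C(\C)CC/C=C(\C)CC/C=C(\C)CC/C=C(\C)CC/C=C(\C)CCC=C(C)C | intermediate
18 | (3Z,5Z)-2-tert-butoxy-4-hydroxy-3-methoxy-5-hexaprenylhepta-1,3,5-trien-1-one (dienylketene) | O=C=C(OC(C)(C)C)/C(OC)=C(O)\C(=C/C)C/C=C(\C)CC/C=C(\C)CC/C=C(\C)CC/C=C(\C)CC/C=C(\C)CCC=C(C)C | intermediate (not isolated)
19 | 2-tert-butoxy-4-hydroxy-3-methoxy-6-methyl-5-hexaprenylcyclohexa-2,4-dien-1-one, racemic | O=C1C(OC(C)(C)C)=C(OC)C(O)=C(C/C=C(\C)CC/C=C(\C)CC/C=C(\C)CC/C=C(\C)CC/C=C(\C)CCC=C(C)C)C1C | intermediate (not isolated)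
20 | 2-tert-butoxy-3-methoxy-6-methyl-5-hexaprenylbenzene-1,4-diol | COc1c(OC(C)(C)C)c(O)c(C)c(C/C=C(\C)CC/C=C(\C)CC/C=C(\C)CC/C=C(\C)CC/C=C(\C)CCC=C(C)C)c1O | intermediate (not isolated)
21 | 2-tert-butoxy-3-methoxy-6-methyl-5-hexaprenylcyclohexa-2,5-diene-1,4-dione | COC1=C(OC(C)(C)C)C(=O)C(C)=C(C/C=C(\C)CC/C=C(\C)CC/C=C(\C)CC/C=C(\C)CC/C=C(\C)CCC=C(C)C)C1=O | intermediate
22 | 3-methoxy-6-methyl-5-hexaprenyl-2-(trimethylsilyloxy)cyclohexa-2,5-diene-1,4-dione | COC1=C(O[Si](C)(C)C)C(=O)C(C)=C(C/C=C(\C)CC/C=C(\C)CC/C=C(\C)CC/C=C(\C)CC/C=C(\C)CCC=C(C)C)C1=O | intermediate (not isolated)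
23 | 3-demethylubiquinone-6: 2-hydroxy-3-methoxy-6-methyl-5-[(2E,6E,10E,14E,18E)-3,7,11,15,19,23-hexamethyltetracosa-2,6,10,14,18,22-hexaen-1-yl]cyclohexa-2,5-diene-1,4-dione | COC1=C(O)C(=O)C(C)=C(C/C=C(\C)CC/C=C(\C)CC/C=C(\C)CC/C=C(\C)CC/C=C(\C)CCC=C(C)C)C1=O | target

Total step count: 12. Longest linear sequence: 9 steps (steps 1, 2, 4, 5, 6, 7, 10, 11, 12).

Steps most likely to fail

Step 10. The alkenyllithium may discriminate poorly between the two ring carbonyl groups of 15; addition at the carbonyl beside the tert-butoxy-bearing carbon would carry the hydroxyl and methoxy groups into exchanged positions on the final ring. The fallback sets out from alkenyllithium 16 and comes back at target 23, and makes the site of addition irrelevant by symmetry. Compound 16 is added to the symmetrical diester 3,4-bis(allyloxy)cyclobut-3-ene-1,2-dione F1 (from squaric acid and allyl alcohol by azeotropic esterification), whose carbonyl groups are equivalent, to give the bis(allyloxy) adduct F2. Pd(PPh3)4 with HCO2H/Et3N should cleave only the allyl group of the vinylogous ester, because the enol-ether allyl group is a far poorer leaving group for zerovalent palladium, and gives the triethylammonium enolate F3. The two oxygens of this cyclobutane-1,3-dione enolate are equivalent, so O-methylation with Me2SO4 can give only the 2-allyloxy-3-methoxy adduct F4. Heating and Ag2O oxidation as in step 11 give allyloxy hydroquinone F5 and then allyloxy quinone F6, and Pd(PPh3)4 with dimedone removes the allyl group to give 23.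

Step 7. Transfer of the hindered stannyl-bearing alkenyl group from zirconium to palladium may be slow, so that allylic transposition or E/Z erosion in the π-allyl intermediate and Stille-type consumption of the vinylstannane product compete. The fallback sets out from bromide 9 and comes back at alkenyllithium 16. Compound 9 alkylates Ph3P=CH2 to give the homologated phosphonium salt triphenyl[(3E,7E,11E,15E,19E)-4,8,12,16,20,24-hexamethylpentacosa-3,7,11,15,19,23-hexaen-1-yl]phosphonium bromide F7. Deprotonation (n-BuLi), iodination (I2, −78 °C), a second deprotonation (NaN(SiMe3)2) and Wittig reaction of the iodo ylide with acetaldehyde (Stork–Zhao-type iodo-olefination) should give mainly the (Z)-vinyl iodide F8; iodine–lithium exchange with t-BuLi (2 equiv, −78 °C) then gives 16 with retention.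

Step 12. Ionization-type side reactions may compete with loss of isobutene: addition to, or cyclization of, the polyprenyl chain, including closure of the first prenyl olefin onto the activated quinone. The fallback sets out from 14 and 16 and comes back at 23; it replaces the tert-butyl group by a silyl group that is removed by fluoride. Compound 14 is silylated (TIPSOTf, Et3N) to 3-methoxy-4-(triisopropylsilyloxy)cyclobut-3-ene-1,2-dione F9. Addition of 16, steered by the bulky silyloxy group in the same sense as in step 10, gives the silyloxy adduct F10. The conditions of step 11 give silyloxy hydroquinone F11 and then silyloxy quinone F12, and Et3N·3HF in THF removes the silyl group to give 23.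

Further compounds
F1 | step 10 | 3,4-bis(prop-2-en-1-yloxy)cyclobut-3-ene-1,2-dione | C=CCOC1=C(OCC=C)C(=O)C1=O
F2 | step 10 | 4-(C27 alkenyl)-4-hydroxy-2,3-bis(prop-2-en-1-yloxy)cyclobut-2-en-1-one (alkenyl 2Z, ring cis to methyl), racemic | C=CCOC1=C(OCC=C)C(=O)C1(O)/C(=C\C)C/C=C(\C)CC/C=C(\C)CC/C=C(\C)CC/C=C(\C)CC/C=C(\C)CCC=C(C)C
F3 | step 10 | triethylammonium 4-(C27 alkenyl)-4-hydroxy-3-oxo-2-(prop-2-en-1-yloxy)cyclobut-1-en-1-olate | CC[NH+](CC)CC.[O-]C1=C(OCC=C)C(=O)C1(O)/C(=C\C)C/C=C(\C)CC/C=C(\C)CC/C=C(\C)CC/C=C(\C)CC/C=C(\C)CCC=C(C)C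
F4 | step 10 | 4-(C27 alkenyl)-4-hydroxy-3-methoxy-2-(prop-2-en-1-yloxy)cyclobut-2-en-1-one, racemic | COC1=C(OCC=C)C(=O)C1(O)/C(=C\C)C/C=C(\C)CC/C=C(\C)CC/C=C(\C)CC/C=C(\C)CC/C=C(\C)CCC=C(C)C
F5 | step 10 | 3-methoxy-6-methyl-5-hexaprenyl-2-(prop-2-en-1-yloxy)benzene-1,4-diol | COc1c(OCC=C)c(O)c(C)c(C/C=C(\C)CC/C=C(\C)CC/C=C(\C)CC/C=C(\C)CC/C=C(\C)CCC=C(C)C)c1O
F6 | step 10 | 3-methoxy-6-methyl-5-hexaprenyl-2-(prop-2-en-1-yloxy)cyclohexa-2,5-diene-1,4-dione | COC1=C(OCC=C)C(=O)C(C)=C(C/C=C(\C)CC/C=C(\C)CC/C=C(\C)CC/C=C(\C)CC/C=C(\C)CCC=C(C)C)C1=O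
F7 | step 7 | triphenyl[(3E,7E,11E,15E,19E)-4,8,12,16,20,24-hexamethylpentacosa-3,7,11,15,19,23-hexaen-1-yl]phosphonium bromide | [Br-].CC(C)=CCC/C(C)=C/CC/C(C)=C/CC/C(C)=C/CC/C(C)=C/CC/C(C)=C/CC[P+](c1ccccc1)(c1ccccc1)c1ccccc1
F8 | step 7 | (2Z,5E,9E,13E,17E,21E)-3-iodo-6,10,14,18,22,26-hexamethylheptacosa-2,5,9,13,17,21,25-heptaene | C/C=C(\I)C/C=C(\C)CC/C=C(\C)CC/C=C(\C)CC/C=C(\C)CC/C=C(\C)CCC=C(C)C
F9 | step 12 | 3-methoxy-4-[tri(propan-2-yl)silyloxy]cyclobut-3-ene-1,2-dione | COC1=C(O[Si](C(C)C)(C(C)C)C(C)C)C(=O)C1=O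
F10 | step 12 | 4-(C27 alkenyl)-4-hydroxy-3-methoxy-2-[tri(propan-2-yl)silyloxy]cyclobut-2-en-1-one, racemic | COC1=C(O[Si](C(C)C)(C(C)C)C(C)C)C(=O)C1(O)/C(=C\C)C/C=C(\C)CC/C=C(\C)CC/C=C(\C)CC/C=C(\C)CC/C=C(\C)CCC=C(C)C
F11 | step 12 | 3-methoxy-6-methyl-5-hexaprenyl-2-[tri(propan-2-yl)silyloxy]benzene-1,4-diol | COc1c(O[Si](C(C)C)(C(C)C)C(C)C)c(O)c(C)c(C/C=C(\C)CC/C=C(\C)CC/C=C(\C)CC/C=C(\C)CC/C=C(\C)CCC=C(C)C)c1O
F12 | step 12 | 3-methoxy-6-methyl-5-hexaprenyl-2-[tri(propan-2-yl)silyloxy]cyclohexa-2,5-diene-1,4-dione | COC1=C(O[Si](C(C)C)(C(C)C)C(C)C)C(=O)C(C)=C(C/C=C(\C)CC/C=C(\C)CC/C=C(\C)CC/C=C(\C)CC/C=C(\C)CCC=C(C)C)C1=O
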